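The route rests on the C1–C8a bond of the 3,4-dihydroisoquinoline. The nitrogen ring (N2, C1, C3, C4, C4a, C8a) is closed last by a Bischler–Napieralski cyclodehydration. Activation of an open-chain (S)-N-acetyl-1-arylpropan-2-amine gives a nitrilium ion that attacks C8a of ring A (the benzo ring of the isoquinoline). C8a is the only free position ortho to the side chain, para to the C6 methoxy and ortho to the C8 methoxy group. One operation creates the C1=N imine and the ring and leaves C3 untouched. The precursor is a biaryl acetamide: its stereocentre comes from an L-alaninol-derived cyclic sulfamidate, its naphthalene from a Dötz benzannulation, and the biaryl bond from a Suzuki coupling.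

Key step: step 8

Assumption: the structure as drawn fixes only C3 as (S) and leaves the configuration of the hindered C5–C1' biaryl axis open; the route therefore controls C3 and is expected to give the axis as a mixture of atropo-diastereomers, which could be separated at the end if a single one were wanted.

Step 1
Reactants: 1 2-bromoanisole; 2 hexacarbonylchromium, Cr(CO)6
Product: 5 pentacarbonyl[methoxy(2-methoxyphenyl)methylidene]chromium, via 2-methoxyphenyllithium 3 (not isolated), via lithium acylchromate 4 (not isolated)
Conditions: n-BuLi, Et2O, −78 °C; Cr(CO)6, Et2O, 0 °C to rt; then Me3OBF4, CH2Cl2/H2O, 0 °C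
Reagents that add atoms: trimethyloxonium tetrafluoroborate, C[O+](C)C.F[B-](F)(F)F
Why: Fischer carbene synthesis: the aryllithium from bromine–lithium exchange adds to a CO ligand of Cr(CO)6 and the hard oxonium salt O-methylates the resulting acylchromate.

Step 2
Reactants: 5 pentacarbonyl[methoxy(2-methoxyphenyl)methylidene]chromium; 6 propyne
Product: 8 4,5-dimethoxy-2-methylnaphthalen-1-ol, via tricarbonylchromium naphthol complex 7 (not isolated)
Conditions: propyne (excess), THF, 50 °C, sealed vessel; then air, Et2O, rt; crude product used directly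
Reagents that add atoms: none
Why: Dötz benzannulation: insertion of the alkyne and of one CO ligand into the carbene, then electrocyclisation onto the only free ortho position of the anisyl ring, should build the second naphthalene ring with the alkyne methyl group next to the new phenol (C2), as is usual for terminal alkynes, and mild air oxidation strips the Cr(CO)3 fragment.

Step 3
Reactants: 8 4,5-dimethoxy-2-methylnaphthalen-1-ol
Product: 9 4,5-dimethoxy-2-methylnaphthalen-1-yl trifluoromethanesulfonate
Conditions: Tf2O, pyridine, CH2Cl2, 0 °C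
Reagents that add atoms: trifluoromethanesulfonic anhydride, O=S(=O)(OS(=O)(=O)C(F)(F)F)C(F)(F)F
Why: O-sulfonylation of the phenol turns C1 into a cross-coupling electrophile at a position fixed unambiguously by the benzannulation.

Step 4
Reactants: 10 1-bromo-3,5-dimethoxybenzene; 11 tert-butyl (4S)-4-methyl-1,2,3-oxathiazolidine-3-carboxylate 2,2-dioxide (cyclic sulfamidate of N-Boc-L-alaninol)
Product: 14 tert-butyl N-[(2S)-1-(3,5-dimethoxyphenyl)propan-2-yl]carbamate, via 3,5-dimethoxyphenylmagnesium bromide 12 (not isolated), via bromomagnesium N-Boc-sulfamate 13 (not isolated)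
Conditions: Mg, THF, reflux; CuI (copper monoiodide, 10 mol %), 11, THF, −30 °C to rt; then 1 M aq. HCl, rt
Reagents that add atoms: none
Why: copper-catalysed SN2 opening of the cyclic sulfamidate by the aryl Grignard reagent occurs at the primary C–O carbon, so the L-alaninol-derived centre is not touched and becomes the (S) centre (later C3), and dilute acid then hydrolyses the N-sulfate while the Boc group should survive.

Step 5
Reactants: 14 tert-butyl N-[(2S)-1-(3,5-dimethoxyphenyl)propan-2-yl]carbamate
Product: 16 N-[(2S)-1-(3,5-dimethoxyphenyl)propan-2-yl]acetamide, via amine hydrochloride 15 (not isolated)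
Conditions: 4 M HCl in 1,4-dioxane, rt; concentrate; then Ac2O, Et3N, CH2Cl2, 0 °C to rt
Reagents that add atoms: acetic anhydride, CC(=O)OC(C)=O
Why: protecting-group exchange by acidolysis of the Boc carbamate and N-acetylation of the liberated amine installs the amide for the key step without touching the stereocentre, HCl being chosen over TFA to limit tert-butylation of the electron-rich ring.

Step 6
Reactants: 16 N-[(2S)-1-(3,5-dimethoxyphenyl)propan-2-yl]acetamide
Product: 17 N-[(2S)-1-(2-bromo-3,5-dimethoxyphenyl)propan-2-yl]acetamide
Conditions: NBS (1.0 equiv), MeCN, 0 °C, dark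
Reagents that add atoms: N-bromosuccinimide, O=C1CCC(=O)N1Br
Why: electrophilic aromatic bromination should occur ortho to the side chain, para to one methoxy group and ortho to the other (the two such positions are equivalent), in preference to the more crowded position between the two methoxy groups.

Step 7
Reactants: 9 4,5-dimethoxy-2-methylnaphthalen-1-yl trifluoromethanesulfonate; 17 N-[(2S)-1-(2-bromo-3,5-dimethoxyphenyl)propan-2-yl]acetamide; 18 bis(pinacolato)diboron
Product: 20 N-[(2S)-1-[2-(4,5-dimethoxy-2-methylnaphthalen-1-yl)-3,5-dimethoxyphenyl]propan-2-yl]acetamide, via naphthyl pinacol boronate 19 (not isolated)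
Conditions: 9, B2pin2 (1.05 equiv), KOAc, Pd(dppf)Cl2 (3 mol %), 1,4-dioxane, 90 °C; then 17, Pd(OAc)2 (5 mol %), SPhos, aq. K3PO4, 100 °C
Reagents that add atoms: none
Why: Miyaura borylation of the triflate followed in the same flask by Suzuki–Miyaura coupling with the aryl bromide forms the tri-ortho-substituted biaryl bond, for which the bulky electron-rich SPhos ligand is suited; the secondary amide is tolerated and the new axis is expected as a mixture of atropo-diastereomers.

Step 8
Reactants: 20 N-[(2S)-1-[2-(4,5-dimethoxy-2-methylnaphthalen-1-yl)-3,5-dimethoxyphenyl]propan-2-yl]acetamide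
Product: 21 O-methylancistrocladinine
Conditions: Tf2O (1.1 equiv), 2-chloropyridine (2 equiv), CH2Cl2, −78 °C to rt; aq. NaHCO3
Reagents that add atoms: none
Why: Tf2O, buffered by the non-nucleophilic 2-chloropyridine, converts the secondary acetamide into an O-triflyl imidate that ionises to an N-alkylnitrilium ion; C8a of ring A attacks its carbon and loss of the proton re-aromatises the ring to give the C1=N imine (Bischler–Napieralski reaction in its electrophilic amide-activation form). The closure is a 6-endo-dig electrophilic aromatic substitution that forms the C1–C8a bond and completes the nitrogen ring N2–C1–C8a–C4a–C4–C3. No new stereocentre is formed, and because the C3–N bond is not broken the (S) configuration from the sulfamidate is carried through. The step needs regioselectivity for C8a over the electron-rich naphthalene: C8a is the only free position ortho to the tether, it is activated by the para C6 and ortho C8 methoxy groups, and attack on the naphthalene would need a ring of nine or more atoms. The low temperature and the absence of strong protic acid should also suppress retro-Ritter loss of acetonitrile and cleavage of the four aryl methyl ethers.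

Compound list

1 | 2-bromoanisole | COc1ccccc1Br | starting material
2 | hexacarbonylchromium | O=C=[Cr](=C=O)(=C=O)(=C=O)(=C=O)=C=O | starting material
3 | 2-methoxyphenyllithium | COc1ccccc1[Li] | intermediate
4 | lithium pentacarbonyl[(2-methoxyphenyl)(oxido)methylidene]chromate (acylchromate) | [Li+].COc1ccccc1C([O-])=[Cr](=C=O)(=C=O)(=C=O)(=C=O)=C=O | intermediate
5 | pentacarbonyl[methoxy(2-methoxyphenyl)methylidene]chromium | COC(c1ccccc1OC)=[Cr](=C=O)(=C=O)(=C=O)(=C=O)=C=O | intermediate
6 | propyne | CC#C | starting material
7 | tricarbonylchromium complex of 4,5-dimethoxy-2-methylnaphthalen-1-ol (arene-bound Cr(CO)3, written as its two parts) | COc1cc(C)c(O)c2cccc(OC)c12.O=C=[Cr](=C=O)=C=O | intermediate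
8 | 4,5-dimethoxy-2-methylnaphthalen-1-ol | COc1cc(C)c(O)c2cccc(OC)c12 | intermediate
9 | 4,5-dimethoxy-2-methylnaphthalen-1-yl trifluoromethanesulfonate | COc1cc(C)c(OS(=O)(=O)C(F)(F)F)c2cccc(OC)c12 | intermediate
10 | 1-bromo-3,5-dimethoxybenzene | COc1cc(Br)cc(OC)c1 | starting material
11 | tert-butyl (4S)-4-methyl-1,2,3-oxathiazolidine-3-carboxylate 2,2-dioxide | C[C@H]1COS(=O)(=O)N1C(=O)OC(C)(C)C | starting material
12 | 3,5-dimethoxyphenylmagnesium bromide | COc1cc(OC)cc([Mg]Br)c1 | intermediate
13 | bromomagnesium (S)-N-(tert-butoxycarbonyl)-N-[1-(3,5-dimethoxyphenyl)propan-2-yl]sulfamate | COc1cc(OC)cc(C[C@H](C)N(C(=O)OC(C)(C)C)S(=O)(=O)[O-])c1.[Mg+2].[Br-] | intermediate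
14 | tert-butyl N-[(2S)-1-(3,5-dimethoxyphenyl)propan-2-yl]carbamate | COc1cc(OC)cc(C[C@H](C)NC(=O)OC(C)(C)C)c1 | intermediate
15 | (2S)-1-(3,5-dimethoxyphenyl)propan-2-aminium chloride | COc1cc(OC)cc(C[C@H](C)[NH3+])c1.[Cl-] | intermediate
16 | N-[(2S)-1-(3,5-dimethoxyphenyl)propan-2-yl]acetamide | COc1cc(OC)cc(C[C@H](C)NC(C)=O)c1 | intermediate
17 | N-[(2S)-1-(2-bromo-3,5-dimethoxyphenyl)propan-2-yl]acetamide | COc1cc(OC)c(Br)c(C[C@H](C)NC(C)=O)c1 | intermediate
18 | bis(pinacolato)diboron | CC1(C)OB(OC1(C)C)B1OC(C)(C)C(C)(C)O1 | starting material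
19 | 2-(4,5-dimethoxy-2-methylnaphthalen-1-yl)-4,4,5,5-tetramethyl-1,3,2-dioxaborolane | COc1cc(C)c(B3OC(C)(C)C(C)(C)O3)c2cccc(OC)c12 | intermediate
20 | N-[(2S)-1-[2-(4,5-dimethoxy-2-methylnaphthalen-1-yl)-3,5-dimethoxyphenyl]propan-2-yl]acetamide | COc1cc(OC)c(-c2c(C)cc(OC)c3c(OC)cccc23)c(C[C@H](C)NC(C)=O)c1 | intermediate
21 | O-methylancistrocladinine, (3S)-5-(4,5-dimethoxy-2-methylnaphthalen-1-yl)-6,8-dimethoxy-1,3-dimethyl-3,4-dihydroisoquinoline | COc1cc(OC)c(-c2c(C)cc(OC)c3c(OC)cccc23)c2c1C(C)=N[C@@H](C)C2 | target

Total step count: 8 steps.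
Longest linear sequence: 5 steps (steps 1, 2, 3, 7, 8; the branch of steps 4, 5, 6, 7, 8 is equally long).

Steps most likely to fail

Step 7. Borylation of the hindered triflate may be slow, and the electron-rich naphthyl boronate may undergo protodeboronation before transmetalation, so that reduced naphthalene and unreacted bromide remain. The fallback exchanges the roles of the two partners. It sets out from bromide 17. Miyaura borylation (B2pin2, KOAc, Pd2(dba)3, XPhos, 1,4-dioxane, 100 °C) would give the isolated pinacol boronate N-[(2S)-1-[3,5-dimethoxy-2-(4,4,5,5-tetramethyl-1,3,2-dioxaborolan-2-yl)phenyl]propan-2-yl]acetamide F1. Suzuki–Miyaura coupling of F1 with triflate 9 (Pd(OAc)2, SPhos, K3PO4, toluene/water, 100 °C) comes back to the route at 20.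

Step 2. The volatile terminal alkyne may oligomerise at the metal, the carbene may be diverted to furan or indene products, or the electron-rich naphthol may be over-oxidised to the quinone during release from chromium. The fallback builds the naphthalene without chromium and sets out from 2-methoxyphenyllithium 3 (made from 1 as in step 1).
- Quenching 3 with diethylcarbamoyl chloride would give N,N-diethyl-2-methoxybenzamide F2.
- Directed ortho-metalation next to the amide (s-BuLi, TMEDA, THF, −78 °C), transmetalation with CuBr·SMe2 and allylation with 3-bromo-2-methylpropene would give N,N-diethyl-2-methoxy-6-(2-methylprop-2-en-1-yl)benzamide F3.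
- Anionic ring annulation of the ortho-allyl benzamide (LDA, THF, −78 °C to rt) should give 8-methoxy-3-methylnaphthalen-1-ol F4.
- O-Methylation (MeI, K2CO3, acetone) would give 1,8-dimethoxy-3-methylnaphthalene F5.
- Bromination (NBS, MeCN, 0 °C), expected para to the 1-methoxy group and ortho to the methyl group, would give 1-bromo-4,5-dimethoxy-2-methylnaphthalene F6.
- Bromine–lithium exchange and borylation (n-BuLi, THF, −78 °C; 2-isopropoxy-4,4,5,5-tetramethyl-1,3,2-dioxaborolane) comes back to the route at boronate 19, here isolated and coupled with 17 under the second set of conditions of step 7 to give 20.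

Step 8. The nitrilium ion may fragment by retro-Ritter loss of acetonitrile, helped by the electron-rich aryl group two carbons from nitrogen, or the activated amide may be consumed by intermolecular attack on the naphthalene. The fallback replaces the nitrilium ion by an N-acyliminium ion that cannot fragment in this way. It sets out from acetamide 20. Oxalyl chloride (CH2Cl2, 0 °C) followed by FeCl3 (−10 °C to rt) should cyclise at C8a to the oxalyl-bridged adduct (5S)-7-(4,5-dimethoxy-2-methylnaphthalen-1-yl)-8,10-dimethoxy-5,10b-dimethyl-5,6-dihydro-10bH-[1,3]oxazolo[2,3-a]isoquinoline-2,3-dione F7, formed as a mixture at C10b, which is of no consequence. Heating F7 in MeOH/H2SO4 removes the oxalyl bridge and comes back to the route at 21, the nitrogen ring still being the last ring closed.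

Further compounds

F1 | step 7 | N-[(2S)-1-[3,5-dimethoxy-2-(4,4,5,5-tetramethyl-1,3,2-dioxaborolan-2-yl)phenyl]propan-2-yl]acetamide | COc1cc(OC)c(B2OC(C)(C)C(C)(C)O2)c(C[C@H](C)NC(C)=O)c1
F2 | step 2 | N,N-diethyl-2-methoxybenzamide | CCN(CC)C(=O)c1ccccc1OC
F3 | step 2 | N,N-diethyl-2-methoxy-6-(2-methylprop-2-en-1-yl)benzamide | CCN(CC)C(=O)c1c(CC(C)=C)cccc1OC
F4 | step 2 | 8-methoxy-3-methylnaphthalen-1-ol | COc1cccc2cc(C)cc(O)c12
F5 | step 2 | 1,8-dimethoxy-3-methylnaphthalene | COc1cc(C)cc2cccc(OC)c12
F6 | step 2 | 1-bromo-4,5-dimethoxy-2-methylnaphthalene | COc1cc(C)c(Br)c2cccc(OC)c12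
F7 | step 8 | (5S)-7-(4,5-dimethoxy-2-methylnaphthalen-1-yl)-8,10-dimethoxy-5,10b-dimethyl-5,6-dihydro-10bH-[1,3]oxazolo[2,3-a]isoquinoline-2,3-dione | COc1cc(OC)c(-c2c(C)cc(OC)c3c(OC)cccc23)c2c1C1(C)OC(=O)C(=O)N1[C@@H](C)C2
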